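The ratio ([J]+[Q])/[G], in a flask where G reacts with Z under the catalyst L to give Q and J, stops climbing in both earlier runs, and it stops higher in alder, which had more Z, than in elm.

all flasks: G 10 mM; L 1 mol%
- elm: Z 1.4 equiv; run made earlier
- alder: Z 6 equiv; run made earlier
- south-east: Z 4.40 equiv; time 25 h
- north-east: Z 2.20 equiv; time 25 h
- south: Z 1.10 equiv; time 25 h

| run | time / h | J / % | Q / % | G / % |
|---|---|---|---|---|
| elm | 2.00 | 52 | 9 | 35 |
| elm | 3.00 | 68 | 5 | 29 |
| elm | 5.00 | 76 | 4 | 18 |
| elm | 8.00 | 82 | 1 | 12 |
| elm | 10.0 | 86 | 3 | 15 |
| elm | 15.0 | 87 | 4 | 13 |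
| elm | 25.0 | 86 | 1 | 11 |
| alder | 1.33 | 70 | 22 | 9 |
| alder | 4.00 | 93 | 3 | 2 |
| alder | 8.00 | 97 | 5 | 1 |
| alder | 10.0 | 95 | 4 | 2 |
| alder | 15.0 | 96 | 3 | 0 |
| alder | 20.0 | 96 | 3 | 1 |
| alder | 25.0 | 98 | 1 | 2 |

(standard deviation of a reading: 1.5 percentage points)

- the numbers in the tables scatter with a standard deviation of 1.5 percentage points

- which of these there is most of at the end, counted by the G in it, south-east (G / Q / J)
- which of these there is most of at the end, counted by the G in it, north-east (G / Q / J)
- which of these there is most of at the end, counted by the G in it, south (G / Q / J)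
- amount of the one of these that there is most of at the end, in percent of the G charged, south-east
- amount of the one of these that there is most of at the end, in percent of the G charged, north-east
- amount of the one of these that there is most of at the end, in percent of the G charged, south

In elm the readings of J still climb from 82% at 8.00 h to 87% at 15.0 h and then stand at 86% at 25.0 h, when elm holds 87.0% as J and Q beside 11% as G, a reading of G that carries a scatter of 1.5 points. That consumption leaves 0.530 equiv of free Z, so the end looks like an equilibrium (thermodynamic control, in the usual term). The reckoning here therefore carries K, the end ratio ([J]+[Q])/[G] per equiv of free Z, which elm puts at 14.9 per equiv, or 1.17 as a decimal logarithm. The logarithm of the end ratio is then 1.17 plus the logarithm of free Z. For a given charge, G left is found by setting the G gone, over the G left, equal to K times free Z, where free Z is the charge less the G gone. Alder then gets 1.32% of G, and its late readings lie between 0% and 2%. South gets 18.8% of G. Taking off the 2.25% of Q read late in elm, J comes to 95.8% in south-east, 92.7% in north-east and 78.9% in south.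

The forecast takes the ratio near 15 per equiv, on the grounds that “Both fit an equilibrium”. It names J, J and J, at 96%, 92% and 78%, a little apart from the figures above.

The flasks give J at 95.6% in south-east, J at 92.6% in north-east and J at 79.3% in south.

    2 L ⇌ D, settled at all times (K = 24500 M⁻¹)
    G + Z ⇌ J (K = 1500 M⁻¹, k = 57.0 M⁻¹ h⁻¹)
    2 L → E (k = 2490 M⁻¹ h⁻¹)
    Q + L ⇌ J + L, rate k4*[L]*[Q] forward; the back reaction follows from the equilibrium constant (k = 128 M⁻¹ h⁻¹)
    G + Z ⇌ Q (K = 39.0 M⁻¹, k = 178 M⁻¹ h⁻¹)

South ends at 79.3% of J, and left ten times as long, to 250 h, it still holds 79.4%, with 18.6% of its G and 26.0% of its own Z free at 25 h. A neighbour of south, charged with 0.440 equiv of Z, is given 60.4% of G by K, and that neighbour ends with 60.3% of G.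

The numbers in the tables are calculated with constants of no real substance; noise was put on by code.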